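The route rests on relocating the oxygen bridge rather than closing the nine-membered oxacycle (C4–C3–C2–C1–C10–C9–C8–C7–O, eunicellane numbering) directly. A furanophane is oxidised (Achmatowicz) to a pyranose whose ring oxygen sits on C8, so the bridged oxacycle has eight members; methyl addition then creates the tertiary C7 hydroxyl. In the key step acylation with the N-methylurocanoyl mixed anhydride traps the ring–chain tautomer in which C7–OH carries the C4 hemiketal: the 8-ring expands to the 9-ring, the 2,5-dihydrofuran forms, C4 is set and the side chain is installed. The feature exploited is the C4 ketone lying 1,4 and 1,5 to the C7/C8 diol across the cis C5=C6 bond.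

Key step: step 19

Remark: eunicellane numbering is used throughout (C1/C10 ring-fusion carbons, C14 isopropyl carbon, C4 hemiketal carbon, C7 methyl carbinol carbon, C8 acyloxy carbon). As drawn, the C1 side chain is cis to the isopropyl group and trans to the C10 side chain; the route is built for exactly this relative configuration.

Step 1
Reactants: 1 3-methylbutanal; 2 but-3-en-2-one
Product: 4 (R)-4-isopropylcyclohex-2-en-1-one [(R)-cryptone], via keto aldehyde 3 (not isolated)
Conditions: (R)-2-[methoxy(diphenyl)methyl]pyrrolidine (5 mol%), ethyl 3,4-dihydroxybenzoate (20 mol%), neat, 4 °C; then LiOH, i-PrOH, rt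
Reagents that add atoms: none
Why: Enamine-mediated organocatalytic Michael addition (attack on the enamine face remote from the diarylmethyl group should set the later C14 as R) followed by intramolecular aldol condensation (Robinson-type annulation).

Step 2
Reactants: 4 (R)-cryptone; 5 (1,3-dioxolan-2-ylmethyl)magnesium bromide
Product: 6 trimethylsilyl enol ether of trans-3-(1,3-dioxolan-2-ylmethyl)-4-isopropylcyclohexanone
Conditions: CuBr·SMe2 (20 mol%), TMSCl, DMPU, THF, −78 → −40 °C; Et3N, then aq. NaHCO3
Reagents that add atoms: chlorotrimethylsilane, C[Si](C)(C)Cl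
Why: Copper-catalysed conjugate addition of a Grignard reagent with silyl trapping of the enolate; addition anti to the isopropyl group gives a centre that step 3 erases, so only the regiodefined enol ether matters.

Step 3
Reactants: 6 trimethylsilyl enol ether
Product: 7 (R)-3-(1,3-dioxolan-2-ylmethyl)-4-isopropylcyclohex-2-en-1-one
Conditions: Pd(OAc)2 (10 mol%), O2 (1 atm), DMSO, rt
Reagents that add atoms: none
Why: Saegusa–Ito oxidation (aerobic variant) of the regiodefined silyl enol ether returns the enone, now carrying the C2–C3 unit on its β-carbon (later C1); C14 is not touched.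

Step 4
Reactants: 7 β-substituted enone; 8 2-bromo-N-methoxy-N-methylacetamide
Product: 10 2-[2-(1,3-dioxolan-2-ylmethyl)-3-isopropyl-6-oxocyclohexyl]-N-methoxy-N-methylacetamide (1,2-trans and 2,3-cis), via silyl enol ether 9 (not isolated)
Conditions: Stryker's reagent [(Ph3P)CuH]6 (5 mol%), PhMe2SiH, toluene, rt; then MeLi (1.0 equiv), THF, 0 °C; then 8, DMPU, −78 → 0 °C
Reagents that add atoms: none
Why: Tandem copper hydride conjugate reduction and enolate alkylation: hydride should add to C1 anti to the pseudoaxial isopropyl group (side chain ends cis to it), and the regiodefined lithium enolate released by MeLi should be alkylated at C10 anti to the adjacent C1 substituent (trans).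

Step 5
Reactants: 10 keto Weinreb amide
Product: 11 2-[2-(1,3-dioxolan-2-ylmethyl)-3-isopropyl-6-(trifluoromethanesulfonyloxy)cyclohex-5-en-1-yl]-N-methoxy-N-methylacetamide
Conditions: LiN(i-Pr)2 (LDA, 1.1 equiv), THF, −78 °C; PhNTf2, −78 → 0 °C; H2O
Reagents that add atoms: N-phenylbis(trifluoromethanesulfonimide), O=S(=O)(N(c1ccccc1)S(=O)(=O)C(F)(F)F)C(F)(F)F
Why: Kinetic deprotonation at the unhindered C12 methylene rather than the tertiary C10–H, then O-triflation of the enolate (vinyl triflate formation), fixes the later C11=C12 position.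

Step 6
Reactants: 11 enol triflate
Product: 12 2-[6-(1,3-dioxolan-2-ylmethyl)-5-isopropyl-2-methylcyclohex-2-en-1-yl]-N-methoxy-N-methylacetamide (1,6-trans and 5,6-cis)
Conditions: MeZnCl (2 equiv), Pd(PPh3)4 (5 mol%), THF, 50 °C
Reagents that add atoms: methylzinc chloride, C[Zn]Cl
Why: Negishi cross-coupling of a vinyl triflate installs the C11 methyl group regiospecifically; the Weinreb amide and acetal are inert to the organozinc.

Step 7
Reactants: 12 cyclohexene Weinreb amide; 13 2,5-dibromofuran
Product: 15 1-(5-bromofuran-2-yl)-2-[6-(1,3-dioxolan-2-ylmethyl)-5-isopropyl-2-methylcyclohex-2-en-1-yl]ethanone, via 5-bromo-2-furyllithium 14 (not isolated)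
Conditions: 13, n-BuLi (1.0 equiv), Et2O, −78 °C; then 12, −78 → −30 °C; H2O
Reagents that add atoms: none
Why: Bromine–lithium exchange followed by Weinreb ketone synthesis; the chelated tetrahedral intermediate prevents over-addition.

Step 8
Reactants: 15 bromofuryl ketone
Product: 16 (S)-1-(5-bromofuran-2-yl)-2-[6-(1,3-dioxolan-2-ylmethyl)-5-isopropyl-2-methylcyclohex-2-en-1-yl]ethanol
Conditions: RuCl(p-cymene)[(S,S)-TsDPEN] (2 mol%), HCO2H–Et3N (5:2), CH2Cl2, 25 °C
Reagents that add atoms: none
Why: Noyori asymmetric transfer hydrogenation of a heteroaryl ketone, where the (S,S)-catalyst should give the (S)-carbinol (C8) under reagent control; the minor diastereomer derived from residual enantiomeric cryptone is removed here.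

Step 9
Reactants: 16 (S)-furyl carbinol
Product: 17 tert-butyldimethylsilyl ether of 16
Conditions: TBSCl, imidazole, DMF, rt
Reagents that add atoms: tert-butyldimethylsilyl chloride, CC(C)(C)[Si](C)(C)Cl
Why: Standard silylation differentiates the C8 oxygen from the C3 hydroxyl that the ring closure will create.

Step 10
Reactants: 17 silyl ether acetal
Product: 18 2-{2-[(S)-2-(5-bromofuran-2-yl)-2-(tert-butyldimethylsilyloxy)ethyl]-6-isopropyl-3-methylcyclohex-3-en-1-yl}acetaldehyde (1,2-trans and 1,6-cis)
Conditions: TESOTf, 2,4,6-collidine, CH2Cl2, 0 °C; then H2O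
Reagents that add atoms: water, O
Why: Chemoselective dioxolane cleavage through a collidinium intermediate (silyl triflate–pyridine base acetal deprotection) frees the C3 aldehyde without ionising the acid-labile furfuryl silyl ether.

Step 11
Reactants: 18 bromofuran aldehyde
Product: 19 [6](2,5)furanophane carbinol (C3–OH as an epimer mixture; C8–OTBS)
Conditions: CrCl2 (8 equiv), NiCl2 (2 mol%), DMSO/THF (3:1), 0.005 M, rt
Reagents that add atoms: none
Why: Intramolecular Nozaki–Hiyama–Kishi coupling of the 2-bromofuran with the aldehyde closes the C3–C4 bond; the C3 configuration is immaterial because step 12 oxidises it.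

Step 12
Reactants: 19 furanophane carbinol
Product: 20 furanophane C3 ketone
Conditions: Dess–Martin periodinane, CH2Cl2, rt
Reagents that add atoms: none
Why: Dess–Martin oxidation of a furyl carbinol to the 2-acylfuran under non-acidic conditions that the silyl ether tolerates.

Step 13
Reactants: 20 furanophane ketone
Product: 21 furanophane C2=C3 enol triflate
Conditions: KN(SiMe3)2 (KHMDS, 1.1 equiv), THF, −78 °C; PhNTf2, −78 → 0 °C; H2O
Reagents that add atoms: N-phenylbis(trifluoromethanesulfonimide), O=S(=O)(N(c1ccccc1)S(=O)(=O)C(F)(F)F)C(F)(F)F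
Why: Enolisation is possible only toward C2, and the ring holds C1 cis to the furan carbon C4, so enolate O-triflation should give the single alkene geometry required.

Step 14
Reactants: 21 enol triflate
Product: 22 furanophane methyl ester (C2=C3–CO2Me; C8–OTBS)
Conditions: Pd(OAc)2 (5 mol%), PPh3 (10 mol%), CO (1 atm), MeOH, Et3N, DMF, 50 °C
Reagents that add atoms: carbon monoxide, [C-]#[O+]; methanol, CO
Why: Palladium-catalysed methoxycarbonylation of a vinyl triflate proceeds with retention of alkene geometry.

Step 15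
Reactants: 22 silyl ether ester
Product: 23 furanophane ester with free C8 hydroxyl
Conditions: n-Bu4NF, THF, 0 °C
Reagents that add atoms: none
Why: Fluoride desilylation liberates the furyl carbinol needed for the furan oxidation.

Step 16
Reactants: 23 furyl carbinol
Product: 24 bridged 6-hydroxy-2H-pyran-3(6H)-one (ring oxygen on C8; C7 ketone; C4 hemiketal)
Conditions: VO(acac)2 (5 mol%), t-BuOOH (1.5 equiv), CH2Cl2, 0 °C → rt
Reagents that add atoms: tert-butyl hydroperoxide, CC(C)(C)OO
Why: Hydroxyl-directed Achmatowicz rearrangement oxidises the furan and not the isolated C11=C12 alkene; the C4 hemiketal configuration is dictated by C8 because the oxygen bridge can only span the carbocycle cis.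

Step 17
Reactants: 24 pyranone hemiketal
Product: 25 pyranose diol (C7 methyl carbinol; C4 hemiketal; eight-membered oxa-bridged ring)
Conditions: MeLi (3 equiv), CeCl3 (3 equiv), THF, −78 °C; H2O
Reagents that add atoms: methyllithium, [Li]C
Why: 1,2-Addition of a methylcerium reagent to the enone carbonyl in preference to the conjugated ester, from the face opposite the five-carbon bridge, should set C7 with methyl anti and hydroxyl syn to the bridge.

Step 18
Reactants: 26 1-methyl-1H-imidazole-4-carbaldehyde; 27 malonic acid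
Product: 28 (E)-3-(1-methyl-1H-imidazol-4-yl)prop-2-enoic acid
Conditions: pyridine, piperidine (cat.), 100 °C
Reagents that add atoms: none
Why: Knoevenagel–Doebner condensation with decarboxylation gives the E acid.

Step 19
Reactants: 25 pyranose diol; 28 (E)-N-methylurocanic acid
Product: 31 target CNP0372023.1, via mixed anhydride 29 (not isolated), via furanose hemiketal diol 30 (not isolated)
Conditions: 28, t-BuCOCl, Et3N, THF, 0 °C → rt; then 25, DMAP, Et3N, (CH2Cl)2, 50 °C
Reagents that add atoms: none
Why: Under DMAP/Et3N the pyranose hemiketal 25 is in ring–chain equilibrium with the open C4 enone, in which C8–OH is free and the tertiary C7–OH can add to the C4 carbonyl instead; both hydroxyls of 25 itself are tertiary and should not be acylated, so the acylpyridinium from 29 esterifies only the secondary C8–OH of the open or furanose tautomer and draws the equilibrium into the 4,7-bridged series (Curtin–Hammett trapping). The closest known reaction type is the acylation-driven pyranose-to-furanose isomerisation of Achmatowicz-derived lactols (ring–chain tautomerism of hydroxy ketones). The 2,5-dihydrofuran closes by 5-exo-trig addition of the C7 oxygen to the C4 ketone, and with it the oxygen bridge moves from C8 to C7, so the eight-membered oxacycle C4–C3–C2–C1–C10–C9–C8–O becomes the nine-membered one by taking in C7. The only stereocentre formed, C4, is fixed by C7 because the one-atom bridge can span the ten-membered carbocycle only cis, which leaves the hydroxyl on the outer face. The step needs chemoselectivity for C8–OH over the C4 hemiketal hydroxyl, secured by the secondary versus fully substituted carbinol difference and a limited excess of 29; once C8 is esterified the pyranose cannot re-form.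

Compound list
1 | 3-methylbutanal (isovaleraldehyde) | CC(C)CC=O | starting material
2 | but-3-en-2-one (methyl vinyl ketone) | CC(=O)C=C | starting material
3 | (R)-2-isopropyl-5-oxohexanal | CC(=O)CC[C@@H](C=O)C(C)C | intermediate
4 | (R)-4-isopropylcyclohex-2-en-1-one, (R)-cryptone | CC(C)[C@@H]1C=CC(=O)CC1 | intermediate
5 | (1,3-dioxolan-2-ylmethyl)magnesium bromide | Br[Mg]CC1OCCO1 | starting material
6 | trimethylsilyl enol ether of trans-3-(1,3-dioxolan-2-ylmethyl)-4-isopropylcyclohexanone | C[Si](C)(C)OC1=C[C@H](CC2OCCO2)[C@@H](C(C)C)CC1 | intermediate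
7 | (R)-3-(1,3-dioxolan-2-ylmethyl)-4-isopropylcyclohex-2-en-1-one | O=C1C=C(CC2OCCO2)[C@@H](C(C)C)CC1 | intermediate
8 | 2-bromo-N-methoxy-N-methylacetamide | CON(C)C(=O)CBr | starting material
9 | dimethyl(phenyl)silyl enol ether of cis-3-(1,3-dioxolan-2-ylmethyl)-4-isopropylcyclohexanone | C[Si](C)(c1ccccc1)OC1=C[C@@H](CC2OCCO2)[C@@H](C(C)C)CC1 | intermediate
10 | 2-[2-(1,3-dioxolan-2-ylmethyl)-3-isopropyl-6-oxocyclohexyl]-N-methoxy-N-methylacetamide (1,2-trans, 2,3-cis) | O1CCOC1C[C@H]2[C@@H](C(C)C)CCC(=O)[C@@H]2CC(=O)N(C)OC | intermediate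
11 | C11 enol triflate of 10 (C11=C12) | O1CCOC1C[C@H]2[C@@H](C(C)C)CC=C(OS(=O)(=O)C(F)(F)F)[C@@H]2CC(=O)N(C)OC | intermediate
12 | 2-[6-(1,3-dioxolan-2-ylmethyl)-5-isopropyl-2-methylcyclohex-2-en-1-yl]-N-methoxy-N-methylacetamide (1,6-trans, 5,6-cis) | O1CCOC1C[C@H]2[C@@H](C(C)C)CC=C(C)[C@@H]2CC(=O)N(C)OC | intermediate
13 | 2,5-dibromofuran | Brc1ccc(Br)o1 | starting material
14 | 5-bromo-2-furyllithium | [Li]c1ccc(Br)o1 | intermediate
15 | 1-(5-bromofuran-2-yl)-2-[6-(1,3-dioxolan-2-ylmethyl)-5-isopropyl-2-methylcyclohex-2-en-1-yl]ethanone | O1CCOC1C[C@H]2[C@@H](C(C)C)CC=C(C)[C@@H]2CC(=O)c3ccc(Br)o3 | intermediate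
16 | (S)-carbinol from 15 (C8–OH) | O1CCOC1C[C@H]2[C@@H](C(C)C)CC=C(C)[C@@H]2C[C@H](O)c3ccc(Br)o3 | intermediate
17 | C8 tert-butyldimethylsilyl ether of 16 | O1CCOC1C[C@H]2[C@@H](C(C)C)CC=C(C)[C@@H]2C[C@H](O[Si](C)(C)C(C)(C)C)c3ccc(Br)o3 | intermediate
18 | C3 aldehyde (2-{2-[(S)-2-(5-bromofuran-2-yl)-2-(TBS-oxy)ethyl]-6-isopropyl-3-methylcyclohex-3-en-1-yl}acetaldehyde) | O=CC[C@H]1[C@@H](C(C)C)CC=C(C)[C@@H]1C[C@H](O[Si](C)(C)C(C)(C)C)c2ccc(Br)o2 | intermediate
19 | [6](2,5)furanophane carbinol (C3–OH epimers, C8–OTBS) | OC1C[C@H]2[C@@H](C(C)C)CC=C(C)[C@@H]2C[C@H](O[Si](C)(C)C(C)(C)C)c2ccc1o2 | intermediate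
20 | furanophane C3 ketone | O=C1C[C@H]2[C@@H](C(C)C)CC=C(C)[C@@H]2C[C@H](O[Si](C)(C)C(C)(C)C)c2ccc1o2 | intermediate
21 | furanophane C2=C3 enol triflate | FC(F)(F)S(=O)(=O)O/C1=C/[C@H]2[C@@H](C(C)C)CC=C(C)[C@@H]2C[C@H](O[Si](C)(C)C(C)(C)C)c2ccc1o2 | intermediate
22 | furanophane methyl ester (C8–OTBS) | COC(=O)/C1=C/[C@H]2[C@@H](C(C)C)CC=C(C)[C@@H]2C[C@H](O[Si](C)(C)C(C)(C)C)c2ccc1o2 | intermediate
23 | furanophane methyl ester (C8–OH) | COC(=O)/C1=C/[C@H]2[C@@H](C(C)C)CC=C(C)[C@@H]2C[C@H](O)c2ccc1o2 | intermediate
24 | bridged pyranone hemiketal (O on C8, C7 ketone, C4–OH) | COC(=O)/C1=C/[C@H]2[C@@H](C(C)C)CC=C(C)[C@@H]2C[C@@H]3O[C@@]1(O)C=CC3=O | intermediate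
25 | pyranose diol (C7 methyl carbinol, C4 hemiketal) | COC(=O)/C1=C/[C@H]2[C@@H](C(C)C)CC=C(C)[C@@H]2C[C@@H]3O[C@@]1(O)C=C[C@]3(C)O | intermediate
26 | 1-methyl-1H-imidazole-4-carbaldehyde | Cn1cnc(C=O)c1 | starting material
27 | malonic acid | OC(=O)CC(=O)O | starting material
28 | (E)-3-(1-methyl-1H-imidazol-4-yl)prop-2-enoic acid | OC(=O)/C=C/c1cn(C)cn1 | intermediate
29 | mixed anhydride of 28 with pivalic acid | CC(C)(C)C(=O)OC(=O)/C=C/c1cn(C)cn1 | intermediate
30 | furanose hemiketal diol (4,7-oxa bridge, C8–OH) | COC(=O)/C1=C/[C@H]2[C@@H](C(C)C)CC=C(C)[C@@H]2C[C@H](O)[C@]2(C)C=C[C@@]1(O)O2 | intermediate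
31 | CNP0372023.1 (C8 (E)-N-methylurocanate of 30) | COC(=O)/C1=C/[C@H]2[C@@H](C(C)C)CC=C(C)[C@@H]2C[C@H](OC(=O)/C=C/c2cn(C)cn2)[C@]2(C)C=C[C@@]1(O)O2 | target

Total step count: 19. Longest linear sequence: 18 (steps 1–17 and 19; step 18 is a one-step side branch).

Steps most likely to fail

Step 19: ring–chain equilibration may be slower than acylation of the anomeric C4 hydroxyl, or esterification of the hindered C8 hydroxyl by the bulky anhydride may be too slow for the sensitive enone. The fallback sets out from 25 and separates ring expansion from side-chain attachment. Acetylation (Ac2O, DMAP, Et3N) uses a small acyl group to trigger the same isomerisation and should give the furanose 8-O-acetate hemiketal F1. PPTS in MeOH then locks C4 as the 4-O-methyl ketal 8-acetate F2. K2CO3 in MeOH frees the 4-O-methyl ketal 8-alcohol F3, which cannot revert to a pyranose. Acylation with 29 (DMAP, Et3N) gives the 4-O-methyl ketal 8-urocanate F4, and mild aqueous acid (camphorsulfonic acid, MeCN/H2O) hydrolyses the ketal and comes back to the route at 31.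

Step 11: the trans-disposed side chains must adopt the diequatorial conformer (isopropyl axial) to close the strained furanophane, so intermolecular coupling and protodebromination of the organochromium may outrun cyclisation. The fallback sets out from 18 and closes the same bond by an anionic acylation. Pinnick oxidation (NaClO2, NaH2PO4, 2-methylbut-2-ene) gives the carboxylic acid F5. Amidation (MeNHOMe·HCl, EDC·HCl, DMAP) gives the Weinreb amide F6. Bromine–lithium exchange with t-BuLi (2.1 equiv, THF, −100 °C, high dilution) is then followed by intramolecular acylation (Parham-type cyclisation), which comes back to the route at ketone 20 without the alcohol stage.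

Step 17: the metal lactolate may open to the enedione, exposing the C4 carbonyl and the ester to the methyl nucleophile, or facial selectivity at C7 may erode. The fallback sets out from 24 and caps the lactol first. Silylation (TESOTf, 2,6-lutidine) gives the 4-O-triethylsilyl pyranone F7. MeLi/CeCl3 then gives the 4-O-triethylsilyl tertiary alcohol F8. HF·pyridine removes the silyl group and comes back to the route at 25.

Further compounds
F1 | step 19 | furanose 8-O-acetate hemiketal | COC(=O)/C1=C/[C@H]2[C@@H](C(C)C)CC=C(C)[C@@H]2C[C@H](OC(C)=O)[C@]2(C)C=C[C@@]1(O)O2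
F2 | step 19 | 4-O-methyl ketal 8-acetate | COC(=O)/C1=C/[C@H]2[C@@H](C(C)C)CC=C(C)[C@@H]2C[C@H](OC(C)=O)[C@]2(C)C=C[C@@]1(OC)O2
F3 | step 19 | 4-O-methyl ketal 8-alcohol | COC(=O)/C1=C/[C@H]2[C@@H](C(C)C)CC=C(C)[C@@H]2C[C@H](O)[C@]2(C)C=C[C@@]1(OC)O2
F4 | step 19 | 4-O-methyl ketal 8-urocanate | COC(=O)/C1=C/[C@H]2[C@@H](C(C)C)CC=C(C)[C@@H]2C[C@H](OC(=O)/C=C/c2cn(C)cn2)[C@]2(C)C=C[C@@]1(OC)O2
F5 | step 11 | carboxylic acid | OC(=O)C[C@H]1[C@@H](C(C)C)CC=C(C)[C@@H]1C[C@H](O[Si](C)(C)C(C)(C)C)c2ccc(Br)o2
F6 | step 11 | Weinreb amide | CON(C)C(=O)C[C@H]1[C@@H](C(C)C)CC=C(C)[C@@H]1C[C@H](O[Si](C)(C)C(C)(C)C)c2ccc(Br)o2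
F7 | step 17 | 4-O-triethylsilyl pyranone | COC(=O)/C1=C/[C@H]2[C@@H](C(C)C)CC=C(C)[C@@H]2C[C@@H]3O[C@@]1(O[Si](CC)(CC)CC)C=CC3=O
F8 | step 17 | 4-O-triethylsilyl tertiary alcohol | COC(=O)/C1=C/[C@H]2[C@@H](C(C)C)CC=C(C)[C@@H]2C[C@@H]3O[C@@]1(O[Si](CC)(CC)CC)C=C[C@]3(C)O
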